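**Retrosynthetic overview**
1. Target ⇒ C–Cl from C–Si (chlorodesilylation with retention) ⇒ Stille union of a side-chain alkenylstannane with (6S)-2-bromo-3,6-dimethylcyclohex-2-en-1-one.
2. The bromoenone ⇒ catalytic enantioselective one-carbon ring expansion (1,2-alkyl shift with loss of N2) of commercial 2-bromo-3-methylcyclopent-2-en-1-one with diazoethane.
3. Stannane ⇒ cis-silylstannation of the N-propargyl amide ⇒ propargylamine + (4E,7S)-7-methoxydodec-4-enoic acid.
4. Acid ⇒ cross-metathesis of (4S)-4-methoxynon-1-ene with pent-4-enoic acid ⇒ O-methylation ⇒ Keck allylation of hexanal.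
5. Ring order: there is one carbocycle; the five-membered ring is bought and expanded to the six-membered ring (setting C6) before the fragments are joined.

Assumption: the antipode of the tris(oxazoline) ligand in step 6 that gives the 6S product is fixed in a first screen (both antipodes are accessible); the route is written for that antipode.

**Step 1**
Reactants: 1 hexanal
Product: 3 (4S)-non-1-en-4-ol, via tin ether 2 (not isolated)
Conditions: allylSnBu3 (1.2 equiv), (R)-BINOL (10 mol %), Ti(OiPr)4 (10 mol %), 4 Å MS, CH2Cl2, −20 °C; aq NaHCO3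
Reagents that add atoms: allyltributylstannane, C=CC[Sn](CCCC)(CCCC)CCCC
Why: Keck asymmetric allylation, in which the (R)-BINOL–Ti(OiPr)4 Lewis acid directs the allyl group to the Re face of the unbranched aldehyde and so sets C4 as S (about 94% ee expected); the tin ether 2 is hydrolysed on work-up.

**Step 2**
Reactants: 3 (4S)-non-1-en-4-ol
Product: 4 (4S)-4-methoxynon-1-ene
Conditions: NaH (1.5 equiv), MeI (2 equiv), THF, 0 °C to rt
Reagents that add atoms: iodomethane, CI
Why: Williamson etherification of the sodium alkoxide with MeI, which does not touch the carbinol stereocentre.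

**Step 3**
Reactants: 4 (4S)-4-methoxynon-1-ene; 5 pent-4-enoic acid (3 equiv)
Product: 6 (4E,7S)-7-methoxydodec-4-enoic acid
Conditions: second-generation Grubbs catalyst RuCl2(=CHPh)(PCy3)(H2IMes) (5 mol %), CH2Cl2, 40 °C; E isomer purified on AgNO3-impregnated silica
Reagents that add atoms: none
Why: Olefin cross-metathesis of two unhindered terminal alkenes, driven by loss of ethene and an excess of the cheap acid 5; the thermodynamic E preference (about 5:1) is upgraded to pure E by argentation chromatography and the remote stereocentre is inert.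

**Step 4**
Reactants: 6 (4E,7S)-7-methoxydodec-4-enoic acid; 7 prop-2-yn-1-amine
Product: 9 (4E,7S)-7-methoxy-N-(prop-2-yn-1-yl)dodec-4-enamide, via acyl imidazolide 8 (not isolated)
Conditions: CDI (1.1 equiv), THF, rt, 1 h; then 7 (1.2 equiv), rt
Reagents that add atoms: 1,1'-carbonyldiimidazole, O=C(n1ccnc1)n1ccnc1 (its imidazolyl group is carried only in 8)
Why: Amide formation through the acyl imidazolide under neutral conditions, which leaves the alkene, the ether and the stereocentre untouched.

**Step 5**
Reactants: 9 (4E,7S)-7-methoxy-N-(prop-2-yn-1-yl)dodec-4-enamide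
Product: 10 (4E,7S)-7-methoxy-N-[(2Z)-2-(tributylstannyl)-3-(trimethylsilyl)prop-2-en-1-yl]dodec-4-enamide
Conditions: Me3SiSnBu3 (1.2 equiv), Pd(PPh3)4 (5 mol %), THF, 65 °C
Reagents that add atoms: tributyl(trimethylsilyl)stannane, C[Si](C)(C)[Sn](CCCC)(CCCC)CCCC
Why: Palladium-catalysed silylstannation, in which zerovalent palladium inserts into the Si–Sn bond and adds it syn across the terminal alkyne with tin on the internal and silicon on the terminal carbon; this fixes the Z geometry that later becomes the E chloroalkene, and the isolated alkene does not react.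

**Step 6**
Reactants: 11 2-bromo-3-methylcyclopent-2-en-1-one
Product: 12 (6S)-2-bromo-3,6-dimethylcyclohex-2-en-1-one
Conditions: CH3CHN2 (1.5 equiv, pre-formed dry toluene solution, added over 2 h), Sc(OTf)3 (10 mol %), 1,1,1-tris[(4S)-4-isopropyl-4,5-dihydrooxazol-2-yl]ethane (12 mol %), toluene, −78 °C
Reagents that add atoms: diazoethane, CC=[N+]=[N-]
Why: Proposed new method: the chiral Sc(OTf)3–tris(oxazoline) Lewis acid activates the enone carbonyl of 11, diazoethane adds through carbon with one prochiral face to one enantiotopic carbonyl face, and the diazonium alkoxide then undergoes a stereospecific 1,2-shift of the saturated C5 anti to the leaving N2 (the electron-poor sp2 C2–Br carbon migrates far less readily, and C5 migration keeps the enone conjugated), which expands the five-membered to the six-membered ring and sets C6 as S; the closest known reaction type is the Sc(OTf)3-catalysed diazoalkane–ketone homologation (Büchner–Curtius–Schlotterbeck or Tiffeneau–Demjanov-type ring expansion), known enantioselectively for saturated cycloalkanones with aryldiazomethanes but not for an α-bromo cycloalkenone with diazoethane.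

**Step 7**
Reactants: 10 (4E,7S)-7-methoxy-N-[(2Z)-2-(tributylstannyl)-3-(trimethylsilyl)prop-2-en-1-yl]dodec-4-enamide; 12 (6S)-2-bromo-3,6-dimethylcyclohex-2-en-1-one
Product: 13 (4E,7S)-N-[(2E)-2-[(5S)-2,5-dimethyl-6-oxocyclohex-1-en-1-yl]-3-(trimethylsilyl)prop-2-en-1-yl]-7-methoxydodec-4-enamide
Conditions: Pd2(dba)3 (5 mol %), AsPh3 (20 mol %), CuI (20 mol %), NMP, 45 °C
Reagents that add atoms: none
Why: Stille coupling under Farina–Liebeskind conditions (AsPh3 and CuI speed up transmetalation of the hindered α-substituted alkenylstannane) with retention at both sp2 carbons; the neutral medium leaves the enolisable C6 stereocentre intact.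

**Step 8**
Reactants: 13 (4E,7S)-N-[(2E)-2-[(5S)-2,5-dimethyl-6-oxocyclohex-1-en-1-yl]-3-(trimethylsilyl)prop-2-en-1-yl]-7-methoxydodec-4-enamide
Product: 14 (4E,7S)-N-[(2E)-3-chloro-2-[(5S)-2,5-dimethyl-6-oxocyclohex-1-en-1-yl]prop-2-en-1-yl]-7-methoxydodec-4-enamide (CNP0332649.2)
Conditions: NCS (1.3 equiv), DMF, 50 °C, dark
Reagents that add atoms: N-chlorosuccinimide, O=C1CCC(=O)N1Cl
Why: Electrophilic ipso-chlorodesilylation, in which Cl+ adds to the silicon-bearing carbon and the β-silyl cation loses the silyl group faster than it rotates, so Cl replaces Si with retention (E chloroalkene); the electron-rich vinylsilane reacts ahead of the disubstituted alkene and the enone.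

**Compound list**
1 | hexanal | CCCCCC=O | starting material
2 | tributyl{[(4S)-non-1-en-4-yl]oxy}stannane (tin ether of 3) | CCCCC[C@@H](CC=C)O[Sn](CCCC)(CCCC)CCCC | intermediate
3 | (4S)-non-1-en-4-ol | CCCCC[C@@H](CC=C)O | intermediate
4 | (4S)-4-methoxynon-1-ene | CCCCC[C@@H](CC=C)OC | intermediate
5 | pent-4-enoic acid | C=CCCC(=O)O | starting material
6 | (4E,7S)-7-methoxydodec-4-enoic acid | CCCCC[C@@H](C/C=C/CCC(=O)O)OC | intermediate
7 | prop-2-yn-1-amine (propargylamine) | C#CCN | starting material
8 | (4E,7S)-1-(1H-imidazol-1-yl)-7-methoxydodec-4-en-1-one (acyl imidazolide) | CCCCC[C@@H](C/C=C/CCC(=O)n1ccnc1)OC | intermediate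
9 | (4E,7S)-7-methoxy-N-(prop-2-yn-1-yl)dodec-4-enamide | CCCCC[C@@H](C/C=C/CCC(=O)NCC#C)OC | intermediate
10 | (4E,7S)-7-methoxy-N-[(2Z)-2-(tributylstannyl)-3-(trimethylsilyl)prop-2-en-1-yl]dodec-4-enamide | CCCCC[C@@H](C/C=C/CCC(=O)NC/C(=C/[Si](C)(C)C)[Sn](CCCC)(CCCC)CCCC)OC | intermediate
11 | 2-bromo-3-methylcyclopent-2-en-1-one | CC1=C(Br)C(=O)CC1 | starting material
12 | (6S)-2-bromo-3,6-dimethylcyclohex-2-en-1-one | C[C@H]1CCC(C)=C(Br)C1=O | intermediate
13 | (4E,7S)-N-[(2E)-2-[(5S)-2,5-dimethyl-6-oxocyclohex-1-en-1-yl]-3-(trimethylsilyl)prop-2-en-1-yl]-7-methoxydodec-4-enamide | CCCCC[C@@H](C/C=C/CCC(=O)NC/C(=C/[Si](C)(C)C)C1=C(C)CC[C@H](C)C1=O)OC | intermediate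
14 | (4E,7S)-N-[(2E)-3-chloro-2-[(5S)-2,5-dimethyl-6-oxocyclohex-1-en-1-yl]prop-2-en-1-yl]-7-methoxydodec-4-enamide | CCCCC[C@@H](C/C=C/CCC(=O)NC/C(=C/Cl)C1=C(C)CC[C@H](C)C1=O)OC | target

**Total step count:** 8.
**Longest linear sequence:** 7 (steps 1, 2, 3, 4, 5, 7, 8); step 6 is a one-step side branch.

**Three steps most likely to fail**

Step 6 (the proposed new step). Possible failures are low enantioselectivity, competing migration of C2 (giving a β,γ-unsaturated regioisomer), epoxide formation or a second homologation. The fallback uses known chemistry only. It does not set out from a numbered compound: commercial 3-methylcyclohex-2-en-1-one F1 (eight non-hydrogen atoms) takes the place of 11, and the sequence comes back to the route at 12. F1 is condensed with (R)-1-amino-2-(methoxymethyl)pyrrolidine (RAMP, 60 °C) to give the RAMP hydrazone of 3-methylcyclohex-2-en-1-one F2. Deprotonation at the α′ position with LiN(iPr)2 (THF, −78 °C) and alkylation with MeI (Enders hydrazone alkylation) gives the (6S)-3,6-dimethylcyclohex-2-en-1-one RAMP hydrazone F3. RAMP is chosen because the SAMP auxiliary gives the R ketone with cyclohexanone and MeI, which has the same priority pattern. Two-phase aqueous oxalic acid/Et2O cleaves the hydrazone without epimerisation to (6S)-3,6-dimethylcyclohex-2-en-1-one F4. Br2 in CH2Cl2 at −20 °C gives (6S)-2,3-dibromo-3,6-dimethylcyclohexan-1-one F5 (not isolated), and brief treatment with Et3N at 0 °C eliminates HBr to give 12.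

Step 7. Both partners are hindered (a tetrasubstituted bromoenone and an α-substituted stannane with a cis silyl group), so slow coupling, protodestannylation or cine substitution may occur. The fallback reverses the polarity; it sets out from 10 and 12 and comes back at 13. I2 (CH2Cl2, 0 °C) converts 10 with retention into (4E,7S)-N-[(2Z)-2-iodo-3-(trimethylsilyl)prop-2-en-1-yl]-7-methoxydodec-4-enamide F6. Luche reduction of 12 (NaBH4, CeCl3·7H2O, MeOH, −40 °C) gives (6S)-2-bromo-3,6-dimethylcyclohex-2-en-1-ol F7 as both C1 epimers, in which C6 can no longer enolise. MeLi (1 equiv) then t-BuLi (2 equiv) in THF at −78 °C give the dilithio species lithium (6S)-2-lithio-3,6-dimethylcyclohex-2-en-1-olate F8, and ZnCl2 converts it into the alkenylzinc reagent lithium (6S)-2-(chlorozincio)-3,6-dimethylcyclohex-2-en-1-olate F9. Negishi coupling of F9 with F6 (Pd(PtBu3)2, THF, rt) gives (4E,7S)-N-[(2E)-2-[(5S)-6-hydroxy-2,5-dimethylcyclohex-1-en-1-yl]-3-(trimethylsilyl)prop-2-en-1-yl]-7-methoxydodec-4-enamide F10. Dess–Martin periodinane (NaHCO3, CH2Cl2) oxidises F10 back to the enone 13.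

Step 8. The β-silyl cation sits next to the allylic amide, whose oxygen may trap it (oxazoline formation, or loss of alkene geometry after elimination). The fallback installs chlorine before the coupling and without a cationic intermediate; it sets out from 9 (and uses 12) and comes back at the target 14. Pd(PPh3)4-catalysed cis-distannation of 9 with Me3SnSnMe3 (THF, 65 °C) gives (4E,7S)-N-[(2Z)-2,3-bis(trimethylstannyl)prop-2-en-1-yl]-7-methoxydodec-4-enamide F11. CuCl2 (2.2 equiv, THF, 0 °C) replaces the less hindered terminal tin by chlorine with retention to give (4E,7S)-N-[(2Z)-3-chloro-2-(trimethylstannyl)prop-2-en-1-yl]-7-methoxydodec-4-enamide F12. Stille coupling of F12 with 12 under the conditions of step 7 gives 14 directly; the smaller cis substituent also eases the coupling.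

**Further compounds**
F1 | step 6 | 3-methylcyclohex-2-en-1-one | CC1=CC(=O)CCC1
F2 | step 6 | RAMP hydrazone of 3-methylcyclohex-2-en-1-one | CC1=CC(=NN2CCC[C@@H]2COC)CCC1
F3 | step 6 | (6S)-3,6-dimethylcyclohex-2-en-1-one RAMP hydrazone | CC1=CC(=NN2CCC[C@@H]2COC)[C@@H](C)CC1
F4 | step 6 | (6S)-3,6-dimethylcyclohex-2-en-1-one | CC1=CC(=O)[C@@H](C)CC1
F5 | step 6 | (6S)-2,3-dibromo-3,6-dimethylcyclohexan-1-one | C[C@H]1CCC(C)(Br)C(Br)C1=O
F6 | step 7 | (4E,7S)-N-[(2Z)-2-iodo-3-(trimethylsilyl)prop-2-en-1-yl]-7-methoxydodec-4-enamide | CCCCC[C@@H](C/C=C/CCC(=O)NC/C(I)=C/[Si](C)(C)C)OC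
F7 | step 7 | (6S)-2-bromo-3,6-dimethylcyclohex-2-en-1-ol | C[C@H]1CCC(C)=C(Br)C1O
F8 | step 7 | lithium (6S)-2-lithio-3,6-dimethylcyclohex-2-en-1-olate | C[C@H]1CCC(C)=C([Li])C1O[Li]
F9 | step 7 | lithium (6S)-2-(chlorozincio)-3,6-dimethylcyclohex-2-en-1-olate | C[C@H]1CCC(C)=C([Zn]Cl)C1O[Li]
F10 | step 7 | (4E,7S)-N-[(2E)-2-[(5S)-6-hydroxy-2,5-dimethylcyclohex-1-en-1-yl]-3-(trimethylsilyl)prop-2-en-1-yl]-7-methoxydodec-4-enamide | CCCCC[C@@H](C/C=C/CCC(=O)NC/C(=C/[Si](C)(C)C)C1=C(C)CC[C@H](C)C1O)OC
F11 | step 8 | (4E,7S)-N-[(2Z)-2,3-bis(trimethylstannyl)prop-2-en-1-yl]-7-methoxydodec-4-enamide | CCCCC[C@@H](C/C=C/CCC(=O)NC/C(=C/[Sn](C)(C)C)[Sn](C)(C)C)OC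
F12 | step 8 | (4E,7S)-N-[(2Z)-3-chloro-2-(trimethylstannyl)prop-2-en-1-yl]-7-methoxydodec-4-enamide | CCCCC[C@@H](C/C=C/CCC(=O)NC/C(=C/Cl)[Sn](C)(C)C)OC
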